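Readings and results stem from a simulated flask on assumed constants; scatter was added.

The pitfall is to treat free catalyst as a plain speed dial, and to expect a flask with 3.50 times the free catalyst to run 3.50 times as fast.

| flask | starting material | free catalyst | time |
|---|---|---|---|
| autumn | 0.150 M | 0.0120 M |  |
| dusk | 0.0600 M | 0.0120 M |  |
| dawn | 0.300 M | 0.0120 M |  |
| spring | 0.150 M | 0.0240 M |  |
| noon | 0.150 M | 0.0420 M | 110 min |

| run | time / min | [starting material] / M |
|---|---|---|
| autumn run | 18 | 0.1220 |
| autumn run | 37 | 0.0976 |
| autumn run | 55 | 0.0784 |
| autumn run | 73 | 0.0621 |
| autumn run | 92 | 0.0485 |
| autumn run | 110 | 0.0384 |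
| dusk run | 18 | 0.0474 |
| dusk run | 37 | 0.0377 |
| dusk run | 55 | 0.0291 |
| dusk run | 73 | 0.0249 |
| dusk run | 92 | 0.0185 |
| dusk run | 110 | 0.0145 |
| dawn run | 18 | 0.2529 |
| dawn run | 37 | 0.2069 |
| dawn run | 55 | 0.1704 |
| dawn run | 73 | 0.1401 |
| dawn run | 92 | 0.1095 |
| dawn run | 110 | 0.0896 |
| spring run | 18 | 0.1092 |
| spring run | 37 | 0.0745 |
| spring run | 55 | 0.0509 |
| spring run | 73 | 0.0369 |
| spring run | 92 | 0.0254 |
| spring run | 110 | 0.0169 |

(each reading ± 8 × 10⁻⁴ M)

- Overall: starting material -> product, with free catalyst as catalyst.
- Constant volume, constant temperature.
- The analysis sees a species whether free or bound.
- An order is taken over about fifteen percent of the charge, up and down.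

* the exponent of [free catalyst] in the starting rate at the charge of the autumn run (at the point where two percent of the starting material have become product)
* the exponent of [starting material] in the starting rate at the charge of the autumn run (at the point where two percent of the starting material have become product) (one fixed amount of product, the same in the runs compared)
* the dusk run starts with 0.0900 M less of starting material than the autumn run, and with no product. Compared where both hold the same amount of starting material, once fifteen percent of what the dusk run was charged with has turned into product, is the dusk run faster, slower or alike (within a tenth)?
* starting material in the noon run at 110 min, as a share of the starting material charged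

I compare two times: the mid-time of the autumn run and that of the spring run, mid-time being the moment when the product made reaches 50 percent of the charge. Both runs hold 0.150 M of starting material and differ in free catalyst, so they pass through the same amounts, and dividing one time by the other removes the clock and leaves a ratio of rates. Interpolating the logarithm of the amount between the two nearest readings, I read the autumn mid-time as 58.4 min and the spring mid-time as 36.7 min. The spring mid-time is shorter than the autumn one, but their ratio is 1.59, while free catalyst went up by a factor of 2.00. Dividing the logarithm of the time ratio by the logarithm of the catalyst ratio gives the catalyst clock exponent, 0.672, an average over that step.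

The noon run has the autumn charge of starting material, so I scale the autumn mid-time by the catalyst ratio raised to this exponent and get 25.2 min. Then 110 min is 4.37 mid-times. Treating the decay as exponential (pseudo-first-order), each mid-time multiplies what is left by 0.5, which leaves 4.84 %.

The forecast gives 0.67 in free catalyst, 0.78 in starting material, alike for the dusk run and 4.5 % for noon, a share lower than mine. On free catalyst its grounds say: “Doubling catalyst raises the rate only about 1.55-fold”.

The flask gives 0.69 in free catalyst, 0.84 in starting material, alike for the dusk run, with a rate ratio of 1.0, and 4.77 % for noon.

    2 free catalyst ⇌ catalyst dimer, settled at all times (59.90 L mol⁻¹)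
    free catalyst + starting material → product + free catalyst (1.956 L mol⁻¹ min⁻¹)
    starting material → product (9.960 × 10⁻⁴ min⁻¹)
    free catalyst + starting material ⇌ idle catalyst-substrate complex, settled at all times (3.970 L mol⁻¹)

With the catalyst clock exponent of 0.672, my 4.37 mid-times leave 4.84 % in the noon run, against the 4.77 % it holds. The order in starting material stands below one because free catalyst pairs with starting material as idle catalyst-substrate complex: the autumn charge reads 0.84 with that pairing and 1.0 without it.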